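## Retrosynthetic overview

1. Target 16 ⇒ alcohol 15 (O-sulfation) ⇒ anilide 14 (reductive C–N cleavage).
2. Key disconnection C12–C13 of 14: racemic α-bromo amide 12 used as an enolonium (α-carbonyl cation) equivalent plus primary alkylzinc 13; a chiral Pybox–nickel catalyst sets C13 while the two halves are joined.
3. 12 ⇒ amide 11 (α-bromination) ⇒ pentenamide 8 + 3-bromofuran 9 (hydroboration/B-alkyl Suzuki); 8 ⇒ N-benzylaniline 6 + pent-4-enoyl chloride 7.
4. 13 ⇒ iodide 5 ⇒ alcohol 4 ⇒ acetate 3 ⇒ (−)-Ambrox 1 by acetolytic ring opening with 1,2-H and 1,2-CH3 shifts (sets C8 and C9, creates the C5=C10 alkene).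
5. Ring order: no ring is built; rings A and B come from 1 (only its oxolane ring is opened) and the furan comes from 9.

Notation: Bic = (1R,2S)-1,2,5,5-tetramethyl-1,2,3,4,5,6,7,8-octahydronaphthalen-1-yl. Labdane-type locants: C8 = ring CH(CH3), C9 = quaternary ring carbon, C5=C10 = ring alkene, C11 and C12 = the two CH2 groups leading to C13, the side-chain stereocentre.

Assumption 1: the target is the free hydrogen sulfate as drawn; it is released by H+ exchange in step 9 and is best stored as its sodium salt.

Assumption 2: the sense of induction in step 7 is assigned by analogy with simple N-benzyl-N-phenyl α-bromo amides ((S)-ligand gives the C13 configuration of 14); if a test coupling shows the opposite sense, the equally available (R)-ligand is used.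

## Route

Step 1
Reactants: 1 (−)-Ambrox, (3aR,5aS,9aS,9bR)-3a,6,6,9a-tetramethyldodecahydronaphtho[2,1-b]furan
Product: 3 2-Bic-ethyl acetate, via ring-opened exocyclic-alkene acetate 2 (not isolated)
Conditions: Ac2O (2.5 equiv), BF3·OEt2 (1.5 equiv), CH2Cl2, −40 → 0 °C; aq. NaHCO3
Reagents that add atoms: acetic anhydride, CC(=O)OC(C)=O
Why: Proposed new method: BF3-activated Ac2O acylates the ether oxygen and the tertiary C8–O bond ionises, the C8 cation (also reached reversibly from the alkene acetates such as 2) undergoes the suprafacial H9α→C8 and CH3-10β→C9 shifts and loses H5 to give the tetrasubstituted alkene while the acetylated oxygen cannot re-close, so C8 (S) and C9 (R, the two methyls cis) are fixed by the substrate; the closest known reaction types are the Lewis-acid/Ac2O acetolysis of tertiary ethers and the BF3·OEt2-induced friedo rearrangement of drimane C8 cations to 5(10)-enes.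

Step 2
Reactants: 3 2-Bic-ethyl acetate
Product: 4 2-Bic-ethanol
Conditions: K2CO3 (0.2 equiv), MeOH, rt
Reagents that add atoms: none
Why: Base-catalysed transesterification (methanolysis of the acetate) frees the primary alcohol under conditions that leave the acid-sensitive tetrasubstituted alkene and both stereocentres untouched.

Step 3
Reactants: 4 2-Bic-ethanol
Product: 5 2-Bic-ethyl iodide
Conditions: PPh3, I2, imidazole (premixed), CH2Cl2, 0 °C → rt
Reagents that add atoms: iodine, II
Why: Appel-type iodination converts the primary alcohol by SN2 displacement of its alkoxyphosphonium, and premixing the reagents leaves no free iodine to attack the hindered alkene.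

Step 4
Reactants: 6 N-benzylaniline; 7 pent-4-enoyl chloride
Product: 8 N-benzyl-N-phenylpent-4-enamide
Conditions: Et3N, CH2Cl2, 0 °C → rt
Reagents that add atoms: none
Why: N-Acylation of the secondary aniline by the acid chloride (Schotten–Baumann-type amide formation) gives the N-benzyl-N-phenyl amide class for which the later nickel coupling is best precedented.

Step 5
Reactants: 8 N-benzyl-N-phenylpent-4-enamide; 9 3-bromofuran
Product: 11 N-benzyl-5-(furan-3-yl)-N-phenylpentanamide, via B-alkyl-9-BBN adduct 10 (not isolated)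
Conditions: 9-BBN (1.1 equiv), THF, 0 °C → rt; then 9, PdCl2(dppf) (3 mol %), aq. K3PO4, DMF, 50 °C
Reagents that add atoms: none
Why: Anti-Markovnikov hydroboration of the terminal alkene followed by B-alkyl Suzuki–Miyaura coupling with the heteroaryl bromide forges the sp3–sp2 bond, the tertiary anilide being inert to one equivalent of 9-BBN at room temperature.

Step 6
Reactants: 11 N-benzyl-5-(furan-3-yl)-N-phenylpentanamide
Product: 12 rac-N-benzyl-2-bromo-5-(furan-3-yl)-N-phenylpentanamide
Conditions: LiN(i-Pr)2 (commercial solution), THF, −78 °C; enolate cannulated into C2Br2Cl4, THF, −78 °C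
Reagents that add atoms: 1,2-dibromo-1,1,2,2-tetrachloroethane, BrC(Cl)(Cl)C(Cl)(Cl)Br
Why: Electrophilic α-bromination of the lithium amide enolate by a halophilic bromine donor that does not attack furans, with inverse addition to suppress proton exchange and dibromination; the product is deliberately racemic.

Step 7
Reactants: 5 2-Bic-ethyl iodide; 12 rac-N-benzyl-2-bromo-5-(furan-3-yl)-N-phenylpentanamide
Product: 14 (2R)-N-benzyl-5-(furan-3-yl)-N-phenyl-2-(2-Bic-ethyl)pentanamide, via alkylzinc iodide 13 (not isolated)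
Conditions: 5 (1.3 equiv), Zn dust, I2 (5 mol %), DMI, 50 °C; then 12, NiCl2·glyme (10 mol %), (S)-i-Pr-Pybox (13 mol %), DMI/THF, 0 °C
Reagents that add atoms: none
Why: Stereoconvergent nickel-catalysed Negishi coupling in which the α-bromo amide acts as an enolonium equivalent, so that the normally nucleophilic α-carbon C13 is joined as an acceptor to the nucleophilic alkylzinc carbon C12: halogen abstraction gives a planar α-amido radical that erases the configuration of rac-12, and the chiral Pybox–nickel complex then forms the C12–C13 bond on one face to give (R)-C13.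

Step 8
Reactants: 14 (2R)-N-benzyl-5-(furan-3-yl)-N-phenyl-2-(2-Bic-ethyl)pentanamide
Product: 15 (2R)-5-(furan-3-yl)-2-(2-Bic-ethyl)pentan-1-ol
Conditions: LiAlH4, THF, 0 °C → rt; Fieser work-up
Reagents that add atoms: none
Why: Hydride addition to the anilide gives a tetrahedral aluminate that expels the weakly basic N-benzylanilide, and the resulting aldehyde is reduced on to the primary alcohol (reductive amide C–N cleavage) without touching the α-stereocentre, the furan or the alkene.

Step 9
Reactants: 15 (2R)-5-(furan-3-yl)-2-(2-Bic-ethyl)pentan-1-ol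
Product: 16 (2R)-5-(furan-3-yl)-2-(2-Bic-ethyl)pentyl hydrogen sulfate (target)
Conditions: SO3·pyridine (3 equiv), pyridine, 0 °C → rt; then Dowex 50W (H+ form), MeOH, 0 °C
Reagents that add atoms: sulfur trioxide–pyridine complex, O=S(=O)([O-])[n+]1ccccc1
Why: O-Sulfation of the unhindered primary alcohol by the mild SO3·pyridine complex is much faster than sulfonation of the furan at room temperature, and no stereocentre is involved.

## Compound list

1 | (−)-Ambrox, (3aR,5aS,9aS,9bR)-3a,6,6,9a-tetramethyldodecahydronaphtho[2,1-b]furan | C1C[C@H]2[C@](C)(O1)CC[C@H]3C(C)(C)CCC[C@]23C | starting material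
2 | 2-[(1S,4aS,8aS)-5,5,8a-trimethyl-2-methylidenedecahydronaphthalen-1-yl]ethyl acetate (formed in the flask in step 1; its ring-alkene isomers behave alike) | CC(=O)OCC[C@H]1C(=C)CC[C@H]2C(C)(C)CCC[C@]12C | intermediate
3 | 2-[(1R,2S)-1,2,5,5-tetramethyl-1,2,3,4,5,6,7,8-octahydronaphthalen-1-yl]ethyl acetate | C[C@H]1CCC2=C(CCCC2(C)C)[C@]1(C)CCOC(C)=O | intermediate
4 | 2-[(1R,2S)-1,2,5,5-tetramethyl-1,2,3,4,5,6,7,8-octahydronaphthalen-1-yl]ethan-1-ol | C[C@H]1CCC2=C(CCCC2(C)C)[C@]1(C)CCO | intermediate
5 | (1R,2S)-1-(2-iodoethyl)-1,2,5,5-tetramethyl-1,2,3,4,5,6,7,8-octahydronaphthalene | C[C@H]1CCC2=C(CCCC2(C)C)[C@]1(C)CCI | intermediate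
6 | N-benzylaniline | C(Nc1ccccc1)c1ccccc1 | starting material
7 | pent-4-enoyl chloride | C=CCCC(=O)Cl | starting material
8 | N-benzyl-N-phenylpent-4-enamide | C=CCCC(=O)N(Cc1ccccc1)c1ccccc1 | intermediate
9 | 3-bromofuran | Brc1ccoc1 | starting material
10 | N-benzyl-5-(9-borabicyclo[3.3.1]nonan-9-yl)-N-phenylpentanamide (formed in the flask in step 5) | O=C(CCCCB1C2CCCC1CCC2)N(Cc1ccccc1)c1ccccc1 | intermediate
11 | N-benzyl-5-(furan-3-yl)-N-phenylpentanamide | O=C(CCCCc1ccoc1)N(Cc1ccccc1)c1ccccc1 | intermediate
12 | rac-N-benzyl-2-bromo-5-(furan-3-yl)-N-phenylpentanamide | O=C(C(Br)CCCc1ccoc1)N(Cc1ccccc1)c1ccccc1 | intermediate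
13 | {2-[(1R,2S)-1,2,5,5-tetramethyl-1,2,3,4,5,6,7,8-octahydronaphthalen-1-yl]ethyl}zinc iodide (formed in the flask in step 7) | C[C@H]1CCC2=C(CCCC2(C)C)[C@]1(C)CC[Zn]I | intermediate
14 | (2R)-N-benzyl-5-(furan-3-yl)-N-phenyl-2-{2-[(1R,2S)-1,2,5,5-tetramethyl-1,2,3,4,5,6,7,8-octahydronaphthalen-1-yl]ethyl}pentanamide | C[C@H]1CCC2=C(CCCC2(C)C)[C@]1(C)CC[C@@H](CCCc1ccoc1)C(=O)N(Cc1ccccc1)c1ccccc1 | intermediate
15 | (2R)-5-(furan-3-yl)-2-{2-[(1R,2S)-1,2,5,5-tetramethyl-1,2,3,4,5,6,7,8-octahydronaphthalen-1-yl]ethyl}pentan-1-ol | C[C@H]1CCC2=C(CCCC2(C)C)[C@]1(C)CC[C@@H](CCCc1ccoc1)CO | intermediate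
16 | (2R)-5-(furan-3-yl)-2-{2-[(1R,2S)-1,2,5,5-tetramethyl-1,2,3,4,5,6,7,8-octahydronaphthalen-1-yl]ethyl}pentyl hydrogen sulfate | C[C@H]1CCC2=C(CCCC2(C)C)[C@]1(C)CC[C@@H](CCCc1ccoc1)COS(=O)(=O)O | target

## Step count and risks

Total step count: 9. Longest linear sequence: 6 (steps 1, 2, 3, 7, 8, 9; the amide branch, steps 4, 5, 6, 7, 8, 9, is equally long).

**Step 7 (key coupling).** The α-amido radical may add to the tethered furan (six-membered ring closure), the furan may bind nickel, and an enantioselectivity below about 90 % would leave a C13 epimer that is hard to remove. The fallback attaches the furan only after the stereocentre exists. It sets out from 8 and from 5 and comes back to the route at 14. Amide 8 is α-brominated as in step 6 (LiN(i-Pr)2, then C2Br2Cl4) to rac-N-benzyl-2-bromo-N-phenylpent-4-enamide F1, a small furan-free electrophile. F1 is coupled with 13 (made from 5 as in step 7) under the same NiCl2·glyme/(S)-i-Pr-Pybox conditions to (2S)-N-benzyl-N-phenyl-2-(2-Bic-ethyl)pent-4-enamide F2. F2 has the same spatial arrangement as 14; the descriptor differs only because allyl outranks the Bic-ethyl chain. 9-BBN then adds to the terminal alkene of F2 to give the B-alkyl-9-BBN adduct F3, which is coupled in the same flask with 9 (PdCl2(dppf), aq. K3PO4, DMF, 50 °C) to give 14. The step count stays at 9 and the longest linear sequence becomes 7.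

**Step 1 (tandem acetolysis and rearrangement).** The alkene acetates may not funnel completely to 3, Ac2O/BF3 may acylate an alkene, and the skeleton may rearrange further. The fallback generates the same C8 cation from a free tertiary alcohol with no acylating agent present. It sets out in place of 1 from commercial (+)-sclareolide F4 and comes back to the route at 3. F4 is reduced (LiAlH4, THF) to ambradiol F5, whose primary hydroxyl is acetylated selectively (Ac2O, pyridine, 0 °C) to ambradiol 12-monoacetate F6. BF3·OEt2 alone (CH2Cl2, −50 → −5 °C) then ionises the tertiary alcohol of F6, and the same 1,2-H and 1,2-CH3 shifts and loss of H5 deliver 3. This costs two extra steps.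

**Step 6 (α-bromination).** Proton exchange between enolate and product can give dibromide and returned 11, and the furan limits the choice of bromine source. The fallback delivers oxygen to the enolate and introduces bromide by substitution. It sets out from 11 and comes back to the route at 12. The potassium enolate of 11 (KN(SiMe3)2, THF, −78 °C) is hydroxylated with 3-phenyl-2-(phenylsulfonyl)oxaziridine to rac-N-benzyl-5-(furan-3-yl)-2-hydroxy-N-phenylpentanamide F7. F7 is converted to 12 with CBr4/PPh3 (CH2Cl2, 0 °C). A second substitution cannot occur and no electrophilic bromine meets the enolate. This costs one extra step.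

## Further compounds

F1 | step 7 | rac-N-benzyl-2-bromo-N-phenylpent-4-enamide | C=CCC(Br)C(=O)N(Cc1ccccc1)c1ccccc1
F2 | step 7 | (2S)-N-benzyl-N-phenyl-2-{2-[(1R,2S)-1,2,5,5-tetramethyl-1,2,3,4,5,6,7,8-octahydronaphthalen-1-yl]ethyl}pent-4-enamide | C[C@H]1CCC2=C(CCCC2(C)C)[C@]1(C)CC[C@@H](CC=C)C(=O)N(Cc1ccccc1)c1ccccc1
F3 | step 7 | (2R)-N-benzyl-5-(9-borabicyclo[3.3.1]nonan-9-yl)-N-phenyl-2-{2-[(1R,2S)-1,2,5,5-tetramethyl-1,2,3,4,5,6,7,8-octahydronaphthalen-1-yl]ethyl}pentanamide | C[C@H]1CCC2=C(CCCC2(C)C)[C@]1(C)CC[C@@H](CCCB3C4CCCC3CCC4)C(=O)N(Cc1ccccc1)c1ccccc1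
F4 | step 1 | (+)-sclareolide, (3aR,5aS,9aS,9bR)-3a,6,6,9a-tetramethyldecahydronaphtho[2,1-b]furan-2(1H)-one | O=C1C[C@H]2[C@](C)(O1)CC[C@H]3C(C)(C)CCC[C@]23C
F5 | step 1 | ambradiol, (1R,2R,4aS,8aS)-1-(2-hydroxyethyl)-2,5,5,8a-tetramethyldecahydronaphthalen-2-ol | OCC[C@H]1[C@](C)(O)CC[C@H]2C(C)(C)CCC[C@]12C
F6 | step 1 | ambradiol 12-monoacetate, 2-[(1R,2R,4aS,8aS)-2-hydroxy-2,5,5,8a-tetramethyldecahydronaphthalen-1-yl]ethyl acetate | CC(=O)OCC[C@H]1[C@](C)(O)CC[C@H]2C(C)(C)CCC[C@]12C
F7 | step 6 | rac-N-benzyl-5-(furan-3-yl)-2-hydroxy-N-phenylpentanamide | O=C(C(O)CCCc1ccoc1)N(Cc1ccccc1)c1ccccc1
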